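## Structural features

Pestalone B is a benzophenone: ring A (C1–C6) and ring B (C1'–C6') are joined only through a ketone carbon bonded to C1 and C1'. There is no further ring and no stereocentre, so no neighbouring stereocentres have to be related; the only stereochemical element is the strongly twisted, freely rotating diaryl ketone. Ring A carries the acyl group at C1, OH at C2, Br at C3, CH3 at C4, H at C5 and OCH3 at C6, so its two oxygens are differentiated and the bromine lies between C2 and C4. Ring B carries CHO at C2', OH at C3', H at C4', OH at C5' and a 3-methylbut-2-enyl (prenyl) group at C6'. All four positions ortho to the ketone (C2, C6, C2', C6') are substituted, so joining two finished arenes through the carbonyl carbon is the classical bottleneck. The fragile groups are: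
- the prenyl alkene next to the free C5' hydroxyl (acid closes a chroman, electrophilic halogen adds);
- the formyl group ortho to the ketone (base-induced hydride transfer to a phthalide, and lactol formation whenever the ketone is a carbinol);
- the aryl bromide (alkyllithiums, zerovalent palladium, hydrogenolysis);
- the electron-rich resorcinol (oxidants).

The real difficulty is to place four different substituents in the right order on ring B beside the hindered ketone, and to have bromine on ring A without ever exposing the prenyl group to a brominating agent. The key step uses the fact that C3'–C4'–C5'–C6' carries O, H, O and prenyl, the pattern of a γ-prenylated acetoacetate, while C1' and C2' both carry carbonyl groups, the pattern of an alkyne flanked by an aroyl and a formyl group.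

## Logic of the disconnections

21 to 20: only the O–CH2 bond of the acetal on the C2 oxygen is cut. The C2 phenol must stay masked as long as an alkynyl ketone sits at C1, because a free ortho-hydroxyl would add to the triple bond, and the mask must also survive lithium amides and direct a metalation. The gain is that 20 already holds every carbon and every substituent of 21. The demand is an unmasking mild enough not to protonate the prenyl alkene beside the C5' hydroxyl.

20 to 11 + 18: C1'–C6' and C2'–C3' are cut, which removes ring B. The ketone carbon stays attached to ring A at the ketone oxidation level, so the tetra-ortho-substituted diaryl ketone never has to be made by an aryl–acyl union. A carbinol at that carbon was rejected because, next to the C2' formyl group, it would close to a lactol that oxidises to a phthalide. The bromine is already in 11, so no brominating agent meets the prenyl group. The demand on the forward step is threefold: the diene terminus bearing the prenyl methylene must bond to C1' and not to C2'; the diene must add to the triple bond and not to a carbonyl group; aromatisation must occur near neutrality so that the acetal on C2 survives.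

18 to 16 to 15: two O–Si bonds are cut in turn. This reduces the diene to a β-keto ester. The demand is that the second deprotonation occurs at the γ-carbon (future C6') and that the dienolate is silylated on oxygen.

15 to 12 + 13: the bond between the γ-carbon of the keto ester and the allylic CH2 is cut. Both pieces are commercial. The demand is alkylation of the dianion at the terminal carbon only, by direct displacement at the primary allylic carbon.

11 to 10: no skeletal bond is cut; both carbonyl groups are taken back to hydroxyl groups. An acetal at the future formyl carbon was rejected: its hydrolysis, slowed by the conjugated ynone, would need acid that the aryl MOM ether is unlikely to outlast. Oxidation of a diol needs no acid and saves one step. The gain is that 10 is a stable, storable compound. The demand is a neutral oxidant and a work-up without water, since 11 is a very strong electrophile.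

10 to 7 + 8: the bond between the carbinol carbon and the alkyne carbon is cut. This gives an aromatic aldehyde and a three-carbon alkynol. The demand is that no alkyllithium is left when 7 is added, so that the C–Br bond is not exchanged.

7 to 5: the C1–CHO bond is cut. C1 lies between the two oxygen substituents, the best site for a directed metalation. The demand is a base that removes this proton without touching the bromine.

5 to 4 to 2 to 1: the O–CH3 bond, the C6–O bond and the O–CH2 bond of the acetal are cut in turn. Starting from 1 fixes the Br/CH3/OH relationship from the outset, which electrophilic bromination of an orcinol ether would not deliver cleanly. The demand is an oxygenation at the one C–H of 2 that no electrophile would choose, the position meta to both OMOM and CH3; a sterically governed C–H borylation answers it.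

## Other disconnections considered

Alternative 1: The cut is on the ring A side of the ketone. C1–C(=O) and C6–O are formed together when the ring A aryne A3 inserts into the carboxyl group of the fully substituted ring B acid A1. In the forward direction CsF would release A3 from the silyl triflate A2. The carboxylate of A1 would add through oxygen to the aryne carbon remote from the MOM ether; the aryl anion formed at C1 would attack the ester carbonyl, and collapse of the four-membered intermediate would move the acyl group to C1 and give ketone A4. With ring A numbered as in 21, the free phenol of A4 sits on C6, the carbon that carries OCH3 in the target, and C2 keeps the MOM ether. The aryne is therefore the C1–C6 aryne, and the oxygen delivered by the acid becomes the methoxy oxygen after methylation.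
- In its favour: the hindered ketone is formed without any organolithium, so the aryl bromide is safe. The substituent order on ring B is settled before the rings are joined; on this point it is better than the chosen plan, which relies on a contest between two carbonyl groups. The two ring A oxygens are differentiated automatically, which equals what the chosen plan achieves by borylation.
- Against it here: A1 is the whole hexasubstituted ring B and would take many steps of its own. The acyl shift from a di-ortho-substituted benzoate onto an aryl anion flanked by a MOM ether should be slow, and simple protonation after O-arylation is the likely leak. A2 needs several steps from a phenol such as 4. After A4 a methylation and the removal of three MOM ethers and an acetal remain, a heavier acid load on the prenyl group than in the chosen plan.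
- Comparison: it is mechanistically more predictable in orientation, but it solves the easy ring and leaves ring B unsolved; the chosen plan builds ring B and the ketone environment in one step and should be clearly shorter.

Alternative 2: The cut takes ring A apart: C1–C2, C2–C3 and C5–C6 are formed, the C1–C6 bond being the triple bond of the alkyne partner. In the forward direction irradiation of diazoketone A5 would give ketene A6 by Wolff rearrangement. A (2+2) addition to the ynol ether A7 would join the ketene carbonyl carbon (C2) to C1 and the ketene α-carbon (C5) to C6. Electrocyclic opening would then break the original C2–C5 bond, 6π closure would join C2 to the bromine-bearing C3, and tautomerisation would give phenol A8, racemic at the silylated carbinol.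
- In its favour: all five substituents of ring A are placed in one operation under neutral conditions. Bromine and methyl come from A5 and the methoxy group from A7. The C2 phenol is born free, so ring A needs no protecting group and no C–H oxygenation; on ring A this alternative is better than the chosen plan.
- Against it here: A7 contains the complete ring B, which still has to be made conventionally, so the hard part of the molecule is untouched. The propargylic carbon of A7 is flanked by a di-ortho-substituted arene and a silyl ether, which should slow the (2+2) step. A5 is a sensitive bromovinyl diazoketone, made with diazo chemistry and photolysed beside a C–Br bond. After A8 the carbinol must still be desilylated and oxidised while the formyl group stays masked, then everything unmasked under acid.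
- Comparison: the chosen plan carries the ketone at the right oxidation level through ring formation and needs one step afterwards; this alternative needs several. Step economy favours the chosen plan; certainty of substituent placement on ring A favours the alternative.

Alternative 3: The cut is C1'–C2' of ring B. In the forward direction triethylamine would make the dioxinone α-carbon of the open-chain precursor A9 (future C2') add to the C1' ketone; loss of water and enolisation of the C5' ketone would give benzodioxinone A10.
- In its favour: the order of substituents on ring B is written into the chain, so there is no regiochemical question; on this point it is better than the chosen plan. The conditions are as mild as those of the chosen cycloaddition, on which it is its equal. The C3' oxygen and the C2' carbon are protected together, and the chemistry follows the polyketide logic of the natural product.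
- Against it here: C2' ends at the carboxylic acid level, so a hydride reduction to the aldehyde must be carried out beside the diaryl ketone, or a protect–reduce–oxidise detour is needed. A9 has a 1,2-diketone next to a 1,3-diketone and a hindered aryl ketone; it would be hard to assemble and would exist as enol and hydrate mixtures with several aldol modes open.
- Comparison: the chosen plan delivers CHO at C2' directly and reaches the target one step after ring closure, from partners that are each a few steps from commercial materials. The alternative is safer in orientation but poorer in oxidation-level economy and in access to its precursor.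

Key step: step 10

Remark on the chemistry: 10 is racemic, 16–18 are used as the geometric mixtures that form (18 is drawn as the 1Z,3Z isomer), and 19 forms as a diastereomer mixture; all of these elements vanish when ring B becomes aromatic.

## Route

Step 1
Reactants: 1 2-bromo-3-methylphenol
Product: 2 2-bromo-1-(methoxymethoxy)-3-methylbenzene
Conditions: MOMCl, i-Pr2NEt, CH2Cl2, 0 °C → rt
Reagents that add atoms: chloromethyl methyl ether (MOMCl), COCCl
Why: O-alkylation of the phenol (Williamson-type acetal formation); the MOM ether is inert to the bases, organolithiums and oxidants used later and serves as a directing group in step 4.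

Step 2
Reactants: 2 2-bromo-1-(methoxymethoxy)-3-methylbenzene
Product: 4 4-bromo-3-(methoxymethoxy)-5-methylphenol, via arylboronic pinacol ester 3 (not isolated)
Conditions: B2pin2, [Ir(OMe)(cod)]2 (1.5 mol%), 4,4'-di-tert-butyl-2,2'-bipyridine (3 mol%), THF, 80 °C; then NaOH (aq), H2O2 (30% aq), 0 °C → rt
Reagents that add atoms: hydrogen peroxide, OO (oxygen of the new phenol); bis(pinacolato)diboron, CC1(C)OB(OC1(C)C)B1OC(C)(C)C(C)(C)O1 (boryl group of 3 only)
Why: Iridium-catalysed C–H borylation is ruled by sterics, and in 2 only the C–H meta to both OMOM and CH3 has no ortho neighbour, so boron should enter there while the C–Br bond is left alone; alkaline peroxide then turns C–B into C–O at the same carbon (boronate oxidation).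

Step 3
Reactants: 4 4-bromo-3-(methoxymethoxy)-5-methylphenol
Product: 5 2-bromo-5-methoxy-1-(methoxymethoxy)-3-methylbenzene
Conditions: MeI, K2CO3, acetone, 50 °C
Reagents that add atoms: iodomethane, CI
Why: Williamson methylation of the only free phenol; this fixes which ring A oxygen is OCH3 and which is masked.

Step 4
Reactants: 5 2-bromo-5-methoxy-1-(methoxymethoxy)-3-methylbenzene
Product: 7 3-bromo-6-methoxy-2-(methoxymethoxy)-4-methylbenzaldehyde, via aryllithium 6 (not isolated)
Conditions: lithium 2,2,6,6-tetramethylpiperidide (from 2,2,6,6-tetramethylpiperidine and n-BuLi), THF, −78 °C; then DMF, −78 → 0 °C; NH4Cl (aq)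
Reagents that add atoms: N,N-dimethylformamide, CN(C)C=O
Why: Directed ortho-metalation at the one C–H flanked by both oxygen substituents (cooperative OMOM/OCH3 direction); a lithium amide deprotonates without bromine–lithium exchange, no hydrogen stands ortho to bromine so no aryne can form, and the aryllithium is formylated by DMF (Bouveault-type formylation).

Step 5
Reactants: 7 3-bromo-6-methoxy-2-(methoxymethoxy)-4-methylbenzaldehyde; 8 prop-2-yn-1-ol
Product: 10 4-[3-bromo-6-methoxy-2-(methoxymethoxy)-4-methylphenyl]but-2-yne-1,4-diol (racemic), via dilithiated prop-2-yn-1-ol 9 (not isolated)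
Conditions: 8 (1.6 equiv), n-BuLi (3.1 equiv), THF, −78 → −20 °C; then 7, −78 → 0 °C; NH4Cl (aq)
Reagents that add atoms: none
Why: 1,2-Addition of a lithium acetylide to the aldehyde; all n-BuLi is consumed by 8 before 7 is added, so the C–Br bond is not exchanged, and the new carbinol centre needs no control because step 6 removes it.

Step 6
Reactants: 10 4-[3-bromo-6-methoxy-2-(methoxymethoxy)-4-methylphenyl]but-2-yne-1,4-diol
Product: 11 4-[3-bromo-6-methoxy-2-(methoxymethoxy)-4-methylphenyl]-4-oxobut-2-ynal
Conditions: Dess–Martin periodinane (3 equiv), NaHCO3, CH2Cl2, 0 °C → rt; filtration through a short silica pad, no aqueous work-up; used at once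
Reagents that add atoms: none
Why: Dess–Martin oxidation of both propargylic alcohols in one operation; the buffered, non-acidic medium spares the MOM ether, and the linear alkyne prevents any lactol from the half-oxidised stage.

Step 7
Reactants: 12 methyl acetoacetate; 13 prenyl bromide (1-bromo-3-methylbut-2-ene)
Product: 15 methyl 7-methyl-3-oxooct-6-enoate, via acetoacetate dianion 14 (not isolated)
Conditions: NaH, THF, 0 °C; n-BuLi, 0 °C; then 13, 0 °C → rt; NH4Cl (aq)
Reagents that add atoms: none
Why: Alkylation of a β-keto ester dianion occurs at the terminal (γ) carbon, its most basic and nucleophilic site, by direct displacement at the primary allylic bromide; this places the prenyl CH2 on the future C6'.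

Step 8
Reactants: 15 methyl 7-methyl-3-oxooct-6-enoate
Product: 16 methyl 7-methyl-3-(trimethylsilyloxy)octa-2,6-dienoate
Conditions: Me3SiCl, Et3N, hexane, rt
Reagents that add atoms: chlorotrimethylsilane, C[Si](C)(C)Cl
Why: O-Silylation of the enolised β-keto ester (silyl enol ether formation); the salt is filtered off and the product is carried on without chromatography.

Step 9
Reactants: 16 methyl 7-methyl-3-(trimethylsilyloxy)octa-2,6-dienoate
Product: 18 (1Z,3Z)-1-methoxy-7-methyl-1,3-bis(trimethylsilyloxy)octa-1,3,6-triene, via lithium dienolate 17 (not isolated)
Conditions: LiN(i-Pr)2, THF, −78 °C; then Me3SiCl, −78 °C → rt; hexane, filtration under argon; used crude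
Reagents that add atoms: chlorotrimethylsilane, C[Si](C)(C)Cl
Why: γ-Deprotonation of the silyloxy enoate gives the extended dienolate, which is silylated on the ester oxygen (silyl ketene acetal formation), the standard entry to 1-alkoxy-1,3-bis(silyloxy)dienes.

Step 10
Reactants: 11 4-[3-bromo-6-methoxy-2-(methoxymethoxy)-4-methylphenyl]-4-oxobut-2-ynal; 18 (1Z,3Z)-1-methoxy-7-methyl-1,3-bis(trimethylsilyloxy)octa-1,3,6-triene (1.5–2 equiv)
Product: 20 2-[3-bromo-6-methoxy-2-(methoxymethoxy)-4-methylbenzoyl]-4,6-dihydroxy-3-(3-methylbut-2-en-1-yl)benzaldehyde, via cycloadduct 19 (not isolated)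
Conditions: toluene, −78 °C → rt; then 0.5 M HCl (aq), THF, 0 °C
Reagents that add atoms: none
Why: This is a normal-electron-demand Diels–Alder reaction between the electron-rich diene 18 and the doubly acceptor-substituted alkyne 11, the known route from 1-alkoxy-1,3-bis(silyloxy)dienes and acetylenic carbonyl compounds to 2,4-dihydroxyaryl carbonyl compounds. Bond formation should be asynchronous: the diene terminus that carries the prenyl methylene, which has the largest HOMO coefficient, bonds first to C1', the alkyne carbon β to the formyl group, and the ketene acetal carbon then bonds to C2'. Ring B is thus closed in one intermolecular (4+2) event that forms C1'–C6' and C2'–C3' and gives the cyclohexa-1,4-diene 19. On the brief acid work-up the silyl ketal at C3' collapses with loss of methanol, the C5' silyl enol ether is hydrolysed and the dienone tautomerises, so ring B becomes aromatic with OH at C3' and C5', CHO at C2' and prenyl at C6'. The two sp3 centres of 19 (C3' and C6') form without control and both become sp2, so no stereocentre has to be set. The selectivity needed is regiochemical: the formyl group has no donor on its carbonyl carbon and is the stronger acceptor, so the LUMO of 11 should be larger at C1' than at C2'; this electronic bias is opposed by the bulk of the aroyl group at C1', so it is not guaranteed. Chemoselectivity for the triple bond over the formyl C=O is sought by using no Lewis acid, a non-polar solvent and low temperature.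

Step 11
Reactants: 20 2-[3-bromo-6-methoxy-2-(methoxymethoxy)-4-methylbenzoyl]-4,6-dihydroxy-3-(3-methylbut-2-en-1-yl)benzaldehyde
Product: 21 pestalone B, 2-(3-bromo-2-hydroxy-6-methoxy-4-methylbenzoyl)-4,6-dihydroxy-3-(3-methylbut-2-en-1-yl)benzaldehyde
Conditions: 1 M HCl (aq), MeOH/THF, 0 °C → rt
Reagents that add atoms: none
Why: Acid-catalysed acetal hydrolysis; the C2 oxygen, ortho to the ketone and to bromine, is a good phenolic leaving group, so this MOM ether should cleave in dilute acid at or below room temperature, where the trisubstituted alkene is not protonated.

## Compound list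

1 | 2-bromo-3-methylphenol | Cc1cccc(O)c1Br | starting material
2 | 2-bromo-1-(methoxymethoxy)-3-methylbenzene | COCOc1cccc(C)c1Br | intermediate
3 | 2-[4-bromo-3-(methoxymethoxy)-5-methylphenyl]-4,4,5,5-tetramethyl-1,3,2-dioxaborolane | COCOc1cc(cc(C)c1Br)B1OC(C)(C)C(C)(C)O1 | intermediate (not isolated)
4 | 4-bromo-3-(methoxymethoxy)-5-methylphenol | COCOc1cc(O)cc(C)c1Br | intermediate
5 | 2-bromo-5-methoxy-1-(methoxymethoxy)-3-methylbenzene | COCOc1cc(OC)cc(C)c1Br | intermediate
6 | [3-bromo-6-methoxy-2-(methoxymethoxy)-4-methylphenyl]lithium | [Li]c1c(OC)cc(C)c(Br)c1OCOC | intermediate (not isolated)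
7 | 3-bromo-6-methoxy-2-(methoxymethoxy)-4-methylbenzaldehyde | COc1cc(C)c(Br)c(OCOC)c1C=O | intermediate
8 | prop-2-yn-1-ol | OCC#C | starting material
9 | dilithiated prop-2-yn-1-ol (lithium 3-lithioprop-2-yn-1-olate) | [Li]OCC#C[Li] | intermediate (not isolated)
10 | 4-[3-bromo-6-methoxy-2-(methoxymethoxy)-4-methylphenyl]but-2-yne-1,4-diol (racemic) | COc1cc(C)c(Br)c(OCOC)c1C(O)C#CCO | intermediate
11 | 4-[3-bromo-6-methoxy-2-(methoxymethoxy)-4-methylphenyl]-4-oxobut-2-ynal | COc1cc(C)c(Br)c(OCOC)c1C(=O)C#CC=O | intermediate
12 | methyl acetoacetate | COC(=O)CC(C)=O | starting material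
13 | prenyl bromide (1-bromo-3-methylbut-2-ene) | CC(C)=CCBr | starting material
14 | sodium lithium dianion of methyl acetoacetate | [Li+].[Na+].COC([O-])=CC(=C)[O-] | intermediate (not isolated)
15 | methyl 7-methyl-3-oxooct-6-enoate | COC(=O)CC(=O)CCC=C(C)C | intermediate
16 | methyl 7-methyl-3-(trimethylsilyloxy)octa-2,6-dienoate (C2=C3 geometry as formed) | COC(=O)C=C(CCC=C(C)C)O[Si](C)(C)C | intermediate
17 | lithium 1-methoxy-7-methyl-3-(trimethylsilyloxy)octa-1,3,6-trien-1-olate | [Li]OC(OC)=CC(O[Si](C)(C)C)=CCC=C(C)C | intermediate (not isolated)
18 | (1Z,3Z)-1-methoxy-7-methyl-1,3-bis(trimethylsilyloxy)octa-1,3,6-triene | CO/C(O[Si](C)(C)C)=C/C(O[Si](C)(C)C)=C/CC=C(C)C | intermediate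
19 | 2-[3-bromo-6-methoxy-2-(methoxymethoxy)-4-methylbenzoyl]-6-methoxy-3-(3-methylbut-2-en-1-yl)-4,6-bis(trimethylsilyloxy)cyclohexa-1,4-diene-1-carbaldehyde (diastereomer mixture) | COC1(O[Si](C)(C)C)C=C(O[Si](C)(C)C)C(CC=C(C)C)C(C(=O)c2c(OC)cc(C)c(Br)c2OCOC)=C1C=O | intermediate (not isolated)
20 | 2-[3-bromo-6-methoxy-2-(methoxymethoxy)-4-methylbenzoyl]-4,6-dihydroxy-3-(3-methylbut-2-en-1-yl)benzaldehyde | COc1cc(C)c(Br)c(OCOC)c1C(=O)c1c(C=O)c(O)cc(O)c1CC=C(C)C | intermediate
21 | pestalone B | COc1cc(C)c(Br)c(O)c1C(=O)c1c(C=O)c(O)cc(O)c1CC=C(C)C | target

## Step count and risks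

Total step count: 11 steps. Longest linear sequence: 8 steps (steps 1–6, 10 and 11); the diene branch (steps 7–9) joins at step 10.

**Step 10 (key step).** Most likely to go wrong is the orientation of the cycloaddition. Bond formation could begin at C2', under control of the aroyl carbonyl, because C2' is the less hindered alkyne carbon; the formyl group is the stronger acceptor but only by a modest margin. A second leak is addition of the diene terminus to the formyl C=O instead of the triple bond.

Fallback: it sets out from 10 and returns to the route at 21. The ketone carbon is carried through the cycloaddition at the alcohol level, so that the formyl group is the only acceptor on the alkyne.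
- Selective oxidation of the primary propargylic alcohol of 10 (TEMPO cat., PhI(OAc)2, CH2Cl2) would give 4-[3-bromo-6-methoxy-2-(methoxymethoxy)-4-methylphenyl]-4-hydroxybut-2-ynal F1.
- Silylation (Et3SiOTf, 2,6-lutidine, CH2Cl2, −78 °C) would give its triethylsilyl ether F2.
- Cycloaddition of F2 with 18 and aromatisation on silica should give the silylated carbinol-aldehyde F3 with unambiguous orientation.
- A free carbinol beside the formyl group would close to a lactol and oxidise to a phthalide, so the oxidation levels are adjusted with both phenols capped. MOMCl and i-Pr2NEt would give the bis(methoxymethyl) ether F4, NaBH4 in MeOH the benzylic alcohol F5, and n-Bu4NF in THF the diol F6.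
- A Swern oxidation ((COCl)2, DMSO, −78 °C; then Et3N), in which both hydroxyls are activated before base is added, would give the keto aldehyde F7.
- Dilute HCl in MeOH/THF would remove the three MOM ethers and give 21.

**Step 4.** Most likely to go wrong is incomplete deprotonation by the amide base, or metalation that drifts to the benzylic methyl group or scrambles bromine between aryllithiums, because the ring proton is activated only by two ether oxygens.

Fallback: it sets out from 4 and returns at 7. The one-carbon unit is delivered intramolecularly from a stronger directing group.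
- 4 with ClC(=O)NEt2 and K2CO3 would give 4-bromo-3-(methoxymethoxy)-5-methylphenyl N,N-diethylcarbamate F8.
- LiN(i-Pr)2 in THF (−78 °C → rt) would lithiate between the carbamate and the MOM ether and trigger the anionic ortho-Fries shift to 3-bromo-N,N-diethyl-6-hydroxy-2-(methoxymethoxy)-4-methylbenzamide F9.
- MeI and K2CO3 would give the methyl ether 3-bromo-N,N-diethyl-6-methoxy-2-(methoxymethoxy)-4-methylbenzamide F10.
- Cp2Zr(H)Cl in THF would reduce the tertiary amide to aldehyde 7.

**Step 6.** Most likely to go wrong is loss of the product by hydration or conjugate addition to the doubly activated triple bond during oxidation and isolation, or stalling at the hindered secondary carbinol.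

Fallback: it sets out from 7 and returns at 11. The two carbonyl groups are unveiled one after the other.
- Lithiated 3,3-diethoxyprop-1-yne (n-BuLi, THF, −78 °C) would add to 7 to give 1-[3-bromo-6-methoxy-2-(methoxymethoxy)-4-methylphenyl]-4,4-diethoxybut-2-yn-1-ol F11.
- Dess–Martin oxidation would give the stable ynone acetal 1-[3-bromo-6-methoxy-2-(methoxymethoxy)-4-methylphenyl]-4,4-diethoxybut-2-yn-1-one F12.
- Brief treatment with wet formic acid at 0 °C, or with an acidic resin in aqueous acetone, would free the aldehyde to give 11. The price is that loss of the MOM ether must be watched.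

**Step 11.** Most likely to go wrong is acid-promoted attack of the C5' hydroxyl on the protonated prenyl alkene (chroman closure) competing with acetal cleavage.

Fallback: it sets out from 20 and returns at 21. The acetal is exchanged for silicon without Brønsted acid and the silyl groups are then removed with fluoride.
- Et3SiOTf and 2,2'-bipyridyl in CH2Cl2 at 0 °C would convert 20 into the tris(triethylsilyl) ether 2-[3-bromo-6-methoxy-4-methyl-2-(triethylsilyloxy)benzoyl]-3-(3-methylbut-2-en-1-yl)-4,6-bis(triethylsilyloxy)benzaldehyde F13.
- n-Bu4NF buffered with AcOH in THF at 0 °C would give 21.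

## Further compounds

F1 | step 10 | 4-[3-bromo-6-methoxy-2-(methoxymethoxy)-4-methylphenyl]-4-hydroxybut-2-ynal (racemic) | COc1cc(C)c(Br)c(OCOC)c1C(O)C#CC=O
F2 | step 10 | 4-[3-bromo-6-methoxy-2-(methoxymethoxy)-4-methylphenyl]-4-(triethylsilyloxy)but-2-ynal (racemic) | COc1cc(C)c(Br)c(OCOC)c1C(O[Si](CC)(CC)CC)C#CC=O
F3 | step 10 | 2-{[3-bromo-6-methoxy-2-(methoxymethoxy)-4-methylphenyl](triethylsilyloxy)methyl}-4,6-dihydroxy-3-(3-methylbut-2-en-1-yl)benzaldehyde (racemic) | COc1cc(C)c(Br)c(OCOC)c1C(O[Si](CC)(CC)CC)c1c(C=O)c(O)cc(O)c1CC=C(C)C
F4 | step 10 | 2-{[3-bromo-6-methoxy-2-(methoxymethoxy)-4-methylphenyl](triethylsilyloxy)methyl}-4,6-bis(methoxymethoxy)-3-(3-methylbut-2-en-1-yl)benzaldehyde (racemic) | COc1cc(C)c(Br)c(OCOC)c1C(O[Si](CC)(CC)CC)c1c(C=O)c(OCOC)cc(OCOC)c1CC=C(C)C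
F5 | step 10 | {2-{[3-bromo-6-methoxy-2-(methoxymethoxy)-4-methylphenyl](triethylsilyloxy)methyl}-4,6-bis(methoxymethoxy)-3-(3-methylbut-2-en-1-yl)phenyl}methanol (racemic) | COc1cc(C)c(Br)c(OCOC)c1C(O[Si](CC)(CC)CC)c1c(CO)c(OCOC)cc(OCOC)c1CC=C(C)C
F6 | step 10 | [3-bromo-6-methoxy-2-(methoxymethoxy)-4-methylphenyl][2-(hydroxymethyl)-3,5-bis(methoxymethoxy)-6-(3-methylbut-2-en-1-yl)phenyl]methanol (racemic) | COc1cc(C)c(Br)c(OCOC)c1C(O)c1c(CO)c(OCOC)cc(OCOC)c1CC=C(C)C
F7 | step 10 | 2-[3-bromo-6-methoxy-2-(methoxymethoxy)-4-methylbenzoyl]-4,6-bis(methoxymethoxy)-3-(3-methylbut-2-en-1-yl)benzaldehyde | COc1cc(C)c(Br)c(OCOC)c1C(=O)c1c(C=O)c(OCOC)cc(OCOC)c1CC=C(C)C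
F8 | step 4 | 4-bromo-3-(methoxymethoxy)-5-methylphenyl N,N-diethylcarbamate | CCN(CC)C(=O)Oc1cc(C)c(Br)c(OCOC)c1
F9 | step 4 | 3-bromo-N,N-diethyl-6-hydroxy-2-(methoxymethoxy)-4-methylbenzamide | CCN(CC)C(=O)c1c(O)cc(C)c(Br)c1OCOC
F10 | step 4 | 3-bromo-N,N-diethyl-6-methoxy-2-(methoxymethoxy)-4-methylbenzamide | CCN(CC)C(=O)c1c(OC)cc(C)c(Br)c1OCOC
F11 | step 6 | 1-[3-bromo-6-methoxy-2-(methoxymethoxy)-4-methylphenyl]-4,4-diethoxybut-2-yn-1-ol (racemic) | CCOC(OCC)C#CC(O)c1c(OC)cc(C)c(Br)c1OCOC
F12 | step 6 | 1-[3-bromo-6-methoxy-2-(methoxymethoxy)-4-methylphenyl]-4,4-diethoxybut-2-yn-1-one | CCOC(OCC)C#CC(=O)c1c(OC)cc(C)c(Br)c1OCOC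
F13 | step 11 | 2-[3-bromo-6-methoxy-4-methyl-2-(triethylsilyloxy)benzoyl]-3-(3-methylbut-2-en-1-yl)-4,6-bis(triethylsilyloxy)benzaldehyde | COc1cc(C)c(Br)c(O[Si](CC)(CC)CC)c1C(=O)c1c(C=O)c(O[Si](CC)(CC)CC)cc(O[Si](CC)(CC)CC)c1CC=C(C)C
A1 | alternative 1 | 2-(dimethoxymethyl)-3,5-bis(methoxymethoxy)-6-(3-methylbut-2-en-1-yl)benzoic acid | OC(=O)c1c(C(OC)OC)c(OCOC)cc(OCOC)c1CC=C(C)C
A2 | alternative 1 | 4-bromo-3-(methoxymethoxy)-5-methyl-2-(trimethylsilyl)phenyl trifluoromethanesulfonate | COCOc1c(Br)c(C)cc(OS(=O)(=O)C(F)(F)F)c1[Si](C)(C)C
A3 | alternative 1 | 4-bromo-3-(methoxymethoxy)-5-methyl-1,2-didehydrobenzene (ring A aryne) | COCOC1=C(Br)C(C)=CC#C1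
A4 | alternative 1 | [3-bromo-6-hydroxy-2-(methoxymethoxy)-4-methylphenyl][2-(dimethoxymethyl)-3,5-bis(methoxymethoxy)-6-(3-methylbut-2-en-1-yl)phenyl]methanone | Oc1cc(C)c(Br)c(OCOC)c1C(=O)c1c(C(OC)OC)c(OCOC)cc(OCOC)c1CC=C(C)C
A5 | alternative 2 | 4-bromo-1-diazo-3-methylbut-3-en-2-one (either alkene geometry) | [N-]=[N+]=CC(=O)C(C)=CBr
A6 | alternative 2 | 4-bromo-3-methylbuta-1,3-dien-1-one (bromovinylketene) | O=C=CC(C)=CBr
A7 | alternative 2 | tert-butyl{1-[2-(dimethoxymethyl)-3,5-bis(methoxymethoxy)-6-(3-methylbut-2-en-1-yl)phenyl]-3-methoxyprop-2-yn-1-yloxy}dimethylsilane (racemic) | COC#CC(O[Si](C)(C)C(C)(C)C)c1c(C(OC)OC)c(OCOC)cc(OCOC)c1CC=C(C)C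
A8 | alternative 2 | 6-bromo-2-{[tert-butyl(dimethyl)silyl]oxy[2-(dimethoxymethyl)-3,5-bis(methoxymethoxy)-6-(3-methylbut-2-en-1-yl)phenyl]methyl}-3-methoxy-5-methylphenol (racemic, one enantiomer drawn) | COc1cc(C)c(Br)c(O)c1[C@H](O[Si](C)(C)C(C)(C)C)c1c(C(OC)OC)c(OCOC)cc(OCOC)c1CC=C(C)C
A9 | alternative 3 | 6-{5-[3-bromo-6-methoxy-2-(methoxymethoxy)-4-methylphenyl]-3-(3-methylbut-2-en-1-yl)-2,4,5-trioxopentyl}-2,2-dimethyl-4H-1,3-dioxin-4-one (racemic, enolisable) | CC1(C)OC(=O)C=C(CC(=O)C(CC=C(C)C)C(=O)C(=O)c2c(OC)cc(C)c(Br)c2OCOC)O1
A10 | alternative 3 | 5-[3-bromo-6-methoxy-2-(methoxymethoxy)-4-methylbenzoyl]-7-hydroxy-2,2-dimethyl-6-(3-methylbut-2-en-1-yl)-4H-1,3-benzodioxin-4-one | CC1(C)OC(=O)c2c(O1)cc(O)c(CC=C(C)C)c2C(=O)c1c(OC)cc(C)c(Br)c1OCOC
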